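**Retrosynthetic overview**
- The strategy rests on the 2,2-dimethyl-2H-pyran fused to ring B at C2'–C3'. Its C2'–C4'' bond sits on the aryl carbon wedged between C1' (which carries the chromenone) and the pyran-oxygen carbon C3'. That bond is cut last, leading back to a 3'-O-(1,1-dimethylpropargyl) ether of the otherwise complete flavonol (gold-catalysed 6-endo-dig hydroarylation).
- Ring C (O1–C2 and C3–OH) comes from a chalcone by Claisen–Schmidt condensation and Algar–Flynn–Oyamada oxidative cyclisation, built while ring B has only one ortho substituent.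
- Ring B aldehyde: the C6' tert-prenyl group comes from a γ-selective Suzuki–Miyaura coupling of a 2-bromobenzoate with prenylB(pin), and the O3' propargyl ether from copper-catalysed alkylation.
- Ring A ketone: C-prenylation of 2,4,6-trihydroxyacetophenone, then bis-MOM protection that leaves free the hydroxyl next to the prenyl group.
- Ring order: ring C first, then the dimethylpyran; acidic removal of all MOM ethers ends the route.

Key step: step 12

Remark: ring B starts from methyl 2-bromo-4,5-dimethoxybenzoate (bromine already para to the future O3'). The C5 hydroxyl is carried as a MOM ether so that ring C can only close through the hydroxyl next to the prenyl group. The propargyl ether is placed on ring B before ring C is built, which avoids a third orthogonal protecting group.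

**Step 1**
Reactants: 1 methyl 2-bromo-4,5-dimethoxybenzoate
Product: 2 methyl 2-bromo-4,5-dihydroxybenzoate
Conditions: BBr3 (3 equiv), CH2Cl2, −78 → 0 °C; aqueous work-up
Reagents that add atoms: none
Why: Lewis-acid cleavage of aryl methyl ethers (bromide attacks the O-methyl group of the boron-complexed ether) should free the catechol while the aryl bromide and, at low temperature, the methyl ester persist.

**Step 2**
Reactants: 2 methyl 2-bromo-4,5-dihydroxybenzoate
Product: 3 methyl 2-bromo-5-hydroxy-4-(methoxymethoxy)benzoate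
Conditions: MOMCl (1.05 equiv), K2CO3 (1.1 equiv), acetone, 0 °C → rt
Reagents that add atoms: chloromethyl methyl ether (MOMCl), COCCl
Why: Williamson-type acetalisation with one equivalent of base should take place at the more acidic 4-hydroxyl (para to the ester), as is usual for protocatechuate-type catechols, leaving the 5-hydroxyl (the future O3') free.

**Step 3**
Reactants: 3 methyl 2-bromo-5-hydroxy-4-(methoxymethoxy)benzoate; 4 prenylboronic acid pinacol ester
Product: 5 methyl 5-hydroxy-4-(methoxymethoxy)-2-(2-methylbut-3-en-2-yl)benzoate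
Conditions: 4 (1.5 equiv), Pd(OAc)2 (3 mol %), electron-poor biaryl diarylphosphine ligand chosen for γ-selectivity (6 mol %), K3PO4 (aq), MeCN, 70 °C
Reagents that add atoms: none
Why: ligand-controlled γ-selective Suzuki–Miyaura coupling of a 3,3-disubstituted allylboronate, in which SE2' transmetalation puts palladium on the tertiary carbon and fast reductive elimination from that σ-allyl species should give the branched (1,1-dimethylallyl) arene; the ester is kept here because an aldehyde would be allylborated by 4.

**Step 4**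
Reactants: 5 methyl 5-hydroxy-4-(methoxymethoxy)-2-(2-methylbut-3-en-2-yl)benzoate; 6 3-chloro-3-methylbut-1-yne
Product: 7 methyl 4-(methoxymethoxy)-2-(2-methylbut-3-en-2-yl)-5-[(2-methylbut-3-yn-2-yl)oxy]benzoate
Conditions: 6 (1.5 equiv), CuCl2·2H2O (1 mol %), DBU, MeCN, 0 °C
Reagents that add atoms: none
Why: copper-catalysed O-alkylation of a phenol with a tertiary propargylic chloride (copper acetylide ionises to a stabilised propargylic cation equivalent that the phenoxide captures) should give the tertiary ether at 0 °C, well below the onset of the propargyl Claisen rearrangement.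

**Step 5**
Reactants: 7 methyl 4-(methoxymethoxy)-2-(2-methylbut-3-en-2-yl)-5-[(2-methylbut-3-yn-2-yl)oxy]benzoate
Product: 8 [4-(methoxymethoxy)-2-(2-methylbut-3-en-2-yl)-5-[(2-methylbut-3-yn-2-yl)oxy]phenyl]methanol
Conditions: i-Bu2AlH (2.5 equiv), CH2Cl2, −78 → 0 °C; aq. sodium potassium tartrate work-up
Reagents that add atoms: none
Why: hydride reduction of the ester to the benzylic alcohol should proceed at low temperature without hydroalumination of the alkyne or alkene and without touching the MOM ether.

**Step 6**
Reactants: 8 [4-(methoxymethoxy)-2-(2-methylbut-3-en-2-yl)-5-[(2-methylbut-3-yn-2-yl)oxy]phenyl]methanol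
Product: 9 4-(methoxymethoxy)-2-(2-methylbut-3-en-2-yl)-5-[(2-methylbut-3-yn-2-yl)oxy]benzaldehyde
Conditions: activated MnO2 (excess), CH2Cl2, rt
Reagents that add atoms: none
Why: MnO2 oxidises benzylic alcohols selectively to aldehydes under neutral conditions that leave the alkyne, the vinyl group and the acetal alone.

**Step 7**
Reactants: 10 2,4,6-trihydroxyacetophenone; 11 prenyl bromide
Product: 12 2,4,6-trihydroxy-3-(3-methylbut-2-en-1-yl)acetophenone
Conditions: 11 (1.0 equiv), DBU, THF, 0 °C → rt
Reagents that add atoms: none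
Why: C-alkylation of the phloroglucinol-type phenoxide at the ring carbon between two hydroxyls should give the mono-C-prenyl ketone (C3 and C5 are equivalent, so one regioisomer), with over-alkylation limited by stoichiometry.

**Step 8**
Reactants: 12 2,4,6-trihydroxy-3-(3-methylbut-2-en-1-yl)acetophenone
Product: 13 2-hydroxy-4,6-bis(methoxymethoxy)-3-(3-methylbut-2-en-1-yl)acetophenone
Conditions: MOMCl (2.2 equiv), i-Pr2NEt, CH2Cl2, 0 °C → rt
Reagents that add atoms: chloromethyl methyl ether (MOMCl), COCCl
Why: MOM protection should take the para hydroxyl and the less hindered ortho hydroxyl, leaving free the hydroxyl that is flanked by the prenyl group and chelated to the carbonyl, which is the oxygen that must become O1.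

**Step 9**
Reactants: 13 2-hydroxy-4,6-bis(methoxymethoxy)-3-(3-methylbut-2-en-1-yl)acetophenone; 9 4-(methoxymethoxy)-2-(2-methylbut-3-en-2-yl)-5-[(2-methylbut-3-yn-2-yl)oxy]benzaldehyde
Product: 14 (E)-1-[2-hydroxy-4,6-bis(methoxymethoxy)-3-(3-methylbut-2-en-1-yl)phenyl]-3-[4-(methoxymethoxy)-2-(2-methylbut-3-en-2-yl)-5-[(2-methylbut-3-yn-2-yl)oxy]phenyl]prop-2-en-1-one
Conditions: KOH, EtOH/H2O, 0 °C → rt
Reagents that add atoms: none
Why: Claisen–Schmidt aldol condensation of the methyl ketone enolate with the non-enolisable aldehyde followed by E1cB dehydration should give the E-enone; the propargyl ether has no propargylic hydrogen and cannot isomerise to an allene in base.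

**Step 10**
Reactants: 14 the (E)-chalcone of step 9
Product: 16 3-hydroxy-5,7-bis(methoxymethoxy)-2-[4-(methoxymethoxy)-2-(2-methylbut-3-en-2-yl)-5-[(2-methylbut-3-yn-2-yl)oxy]phenyl]-8-(3-methylbut-2-en-1-yl)-4H-chromen-4-one, via trans-dihydroflavonol 15 (not isolated)
Conditions: 30% H2O2 (aq), NaOH (aq), MeOH, 0 °C → rt
Reagents that add atoms: hydrogen peroxide, OO
Why: Algar–Flynn–Oyamada oxidative cyclisation, in which the 2'-phenoxide adds 6-endo to the enone β-carbon while the enolate is hydroxylated by peroxide and the resulting trans-dihydroflavonol is dehydrogenated by alkaline peroxide, should give the flavonol with the prenyl group at C8 because the other ortho oxygen is blocked as its MOM ether; the two stereocentres of 15 are erased, and the isolated alkenes and alkyne do not react with nucleophilic peroxide.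

**Step 11**
Reactants: 16 the 3-hydroxyflavone of step 10
Product: 17 3,5,7-tris(methoxymethoxy)-2-[4-(methoxymethoxy)-2-(2-methylbut-3-en-2-yl)-5-[(2-methylbut-3-yn-2-yl)oxy]phenyl]-8-(3-methylbut-2-en-1-yl)-4H-chromen-4-one
Conditions: MOMCl (1.5 equiv), i-Pr2NEt, CH2Cl2, 0 °C → rt
Reagents that add atoms: chloromethyl methyl ether (MOMCl), COCCl
Why: O-alkylation of the acidic flavonol 3-hydroxyl should mask the only remaining protic, potentially gold-binding oxygen nucleophile before the π-acid step.

**Step 12**
Reactants: 17 the 3'-O-(2-methylbut-3-yn-2-yl) flavonol 3,5,7,4'-tetrakis(methoxymethyl) ether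
Product: 18 3,5,7-tris(methoxymethoxy)-2-[8-(methoxymethoxy)-2,2-dimethyl-6-(2-methylbut-3-en-2-yl)-2H-chromen-5-yl]-8-(3-methylbut-2-en-1-yl)-4H-chromen-4-one
Conditions: Ph3PAuCl (5 mol %), AgSbF6 (5 mol %), CH2Cl2, 0 °C → rt
Reagents that add atoms: none
Why: Ph3PAu+ (monovalent gold, formed by chloride abstraction with AgSbF6) binds the terminal alkyne, and C2', the only free carbon ortho to O3', attacks the alkyne terminus anti to gold in a Friedel–Crafts manner; rearomatisation of the arenium ion and protodeauration of the vinylgold species release the 2H-chromene and the catalyst. The closest known reaction is the gold- or platinum-catalysed intramolecular hydroarylation of aryl propargyl ethers to 2H-chromenes. The pyran ring closes in the 6-endo-dig mode, which a terminal alkyne favours over 5-exo-dig closure to a 3-methylenedihydrobenzofuran. No stereocentre is created. Site selectivity needs nothing beyond the substrate, since C4' carries the MOM ether and the gem-dimethyl group holds the alkyne folded over C2'; chemoselectivity for the alkyne over the prenyl and vinyl alkenes rests on the alkynophilicity of cationic gold. Ring B is twisted out of conjugation with the chromenone by the C6' tert-prenyl group, so C2' keeps the donor effect of O3' despite its crowding.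

**Step 13**
Reactants: 18 the pyrano-fused flavonol tetrakis(methoxymethyl) ether
Product: 19 3,5,7-trihydroxy-2-[8-hydroxy-2,2-dimethyl-6-(2-methylbut-3-en-2-yl)-2H-chromen-5-yl]-8-(3-methylbut-2-en-1-yl)-4H-chromen-4-one (CNP0241222.0)
Conditions: 3 M HCl (aq)/MeOH, rt → 40 °C
Reagents that add atoms: none
Why: acid-catalysed acetal exchange with methanol should remove all four MOM ethers, and the mild temperature is chosen so that the prenyl group does not add to the neighbouring C7 hydroxyl and the chromene alkene does not add methanol.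

**Compound list**
1 | methyl 2-bromo-4,5-dimethoxybenzoate | COC(=O)c1cc(OC)c(OC)cc1Br | starting material
2 | methyl 2-bromo-4,5-dihydroxybenzoate | COC(=O)c1cc(O)c(O)cc1Br | intermediate
3 | methyl 2-bromo-5-hydroxy-4-(methoxymethoxy)benzoate | COC(=O)c1cc(O)c(OCOC)cc1Br | intermediate
4 | prenylboronic acid pinacol ester, 4,4,5,5-tetramethyl-2-(3-methylbut-2-en-1-yl)-1,3,2-dioxaborolane | CC(C)=CCB1OC(C)(C)C(C)(C)O1 | starting material
5 | methyl 5-hydroxy-4-(methoxymethoxy)-2-(2-methylbut-3-en-2-yl)benzoate | COC(=O)c1cc(O)c(OCOC)cc1C(C)(C)C=C | intermediate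
6 | 3-chloro-3-methylbut-1-yne | CC(C)(Cl)C#C | starting material
7 | methyl 4-(methoxymethoxy)-2-(2-methylbut-3-en-2-yl)-5-[(2-methylbut-3-yn-2-yl)oxy]benzoate | COC(=O)c1cc(OC(C)(C)C#C)c(OCOC)cc1C(C)(C)C=C | intermediate
8 | [4-(methoxymethoxy)-2-(2-methylbut-3-en-2-yl)-5-[(2-methylbut-3-yn-2-yl)oxy]phenyl]methanol | OCc1cc(OC(C)(C)C#C)c(OCOC)cc1C(C)(C)C=C | intermediate
9 | 4-(methoxymethoxy)-2-(2-methylbut-3-en-2-yl)-5-[(2-methylbut-3-yn-2-yl)oxy]benzaldehyde | O=Cc1cc(OC(C)(C)C#C)c(OCOC)cc1C(C)(C)C=C | intermediate
10 | 2,4,6-trihydroxyacetophenone | CC(=O)c1c(O)cc(O)cc1O | starting material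
11 | prenyl bromide, 1-bromo-3-methylbut-2-ene | CC(C)=CCBr | starting material
12 | 2,4,6-trihydroxy-3-(3-methylbut-2-en-1-yl)acetophenone | CC(=O)c1c(O)cc(O)c(CC=C(C)C)c1O | intermediate
13 | 2-hydroxy-4,6-bis(methoxymethoxy)-3-(3-methylbut-2-en-1-yl)acetophenone | CC(=O)c1c(OCOC)cc(OCOC)c(CC=C(C)C)c1O | intermediate
14 | (E)-1-[2-hydroxy-4,6-bis(methoxymethoxy)-3-(3-methylbut-2-en-1-yl)phenyl]-3-[4-(methoxymethoxy)-2-(2-methylbut-3-en-2-yl)-5-[(2-methylbut-3-yn-2-yl)oxy]phenyl]prop-2-en-1-one | O=C(/C=C/c1cc(OC(C)(C)C#C)c(OCOC)cc1C(C)(C)C=C)c1c(OCOC)cc(OCOC)c(CC=C(C)C)c1O | intermediate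
15 | rac-(2,3-trans)-3-hydroxy-5,7-bis(methoxymethoxy)-2-[4-(methoxymethoxy)-2-(2-methylbut-3-en-2-yl)-5-[(2-methylbut-3-yn-2-yl)oxy]phenyl]-8-(3-methylbut-2-en-1-yl)chroman-4-one (dihydroflavonol; racemic, one enantiomer drawn; not isolated) | C=CC(C)(C)c1cc(OCOC)c(OC(C)(C)C#C)cc1[C@@H]1[C@@H](O)C(=O)c2c(OCOC)cc(OCOC)c(CC=C(C)C)c2O1 | intermediate
16 | 3-hydroxy-5,7-bis(methoxymethoxy)-2-[4-(methoxymethoxy)-2-(2-methylbut-3-en-2-yl)-5-[(2-methylbut-3-yn-2-yl)oxy]phenyl]-8-(3-methylbut-2-en-1-yl)-4H-chromen-4-one | O=c1c(O)c(-c2cc(OC(C)(C)C#C)c(OCOC)cc2C(C)(C)C=C)oc2c(CC=C(C)C)c(OCOC)cc(OCOC)c12 | intermediate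
17 | 3,5,7-tris(methoxymethoxy)-2-[4-(methoxymethoxy)-2-(2-methylbut-3-en-2-yl)-5-[(2-methylbut-3-yn-2-yl)oxy]phenyl]-8-(3-methylbut-2-en-1-yl)-4H-chromen-4-one (key-step precursor) | O=c1c(OCOC)c(-c2cc(OC(C)(C)C#C)c(OCOC)cc2C(C)(C)C=C)oc2c(CC=C(C)C)c(OCOC)cc(OCOC)c12 | intermediate
18 | 3,5,7-tris(methoxymethoxy)-2-[8-(methoxymethoxy)-2,2-dimethyl-6-(2-methylbut-3-en-2-yl)-2H-chromen-5-yl]-8-(3-methylbut-2-en-1-yl)-4H-chromen-4-one (key-step product) | O=c1c(OCOC)c(-c2c(C(C)(C)C=C)cc(OCOC)c3OC(C)(C)C=Cc23)oc2c(CC=C(C)C)c(OCOC)cc(OCOC)c12 | intermediate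
19 | 3,5,7-trihydroxy-2-[8-hydroxy-2,2-dimethyl-6-(2-methylbut-3-en-2-yl)-2H-chromen-5-yl]-8-(3-methylbut-2-en-1-yl)-4H-chromen-4-one | C=CC(C)(C)c1cc(O)c2c(c1-c1oc3c(CC=C(C)C)c(O)cc(O)c3c(=O)c1O)C=CC(C)(C)O2 | target

**Step count**
Total: 13 steps. Longest linear sequence: 11 steps (steps 1–6, then 9–13); the ring A branch (steps 7–8) joins at step 9.

**Steps most likely to fail**

Step 3 (branch-selective coupling). The allylpalladium intermediate may undergo σ–π–σ isomerisation faster than reductive elimination at the carbon next to the ortho ester, so that branch selectivity erodes towards the linear prenyl arene, and protodeboronation of 4 may compete. The fallback sets out from 3 and comes back at 5, building the quaternary carbon stepwise. Palladium-catalysed α-arylation of isobutyraldehyde with 3 ([Pd(C3H5)Cl]2, 1,1'-bis(diphenylphosphino)ferrocene, Cs2CO3, dioxane, 80 °C) should give methyl 5-hydroxy-4-(methoxymethoxy)-2-(2-methyl-1-oxopropan-2-yl)benzoate F1. Wittig methylenation of F1 (Ph3PCH3Br, KOt-Bu in excess, THF, 0 °C) should then deliver 5, with no regiochemical ambiguity.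

Step 10 (oxidative cyclisation). The 6'-alkoxy group and the hindered β-aryl group may divert the reaction through enone epoxidation and 5-exo ring closure (aurone formation) instead of 6-endo closure. The fallback sets out from 14 and comes back at 15 and then 16, separating ring closure from C3 oxygenation. Oxa-Michael cyclisation of 14 (NaOAc, EtOH, reflux) can only close 6-endo and should give racemic 5,7-bis(methoxymethoxy)-2-[4-(methoxymethoxy)-2-(2-methylbut-3-en-2-yl)-5-[(2-methylbut-3-yn-2-yl)oxy]phenyl]-8-(3-methylbut-2-en-1-yl)chroman-4-one F2. Kinetic enolisation of F2 (LiN(SiMe3)2, THF, −78 °C, which spares the less acidic alkyne C–H) and hydroxylation with 2-(phenylsulfonyl)-3-phenyloxaziridine anti to the 2-aryl group should give the trans-dihydroflavonol 15. Alkaline hydrogen peroxide, as in the second stage of step 10, then dehydrogenates 15 to 16.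

Step 12 (key step). Attack of the crowded C2' on the gold-activated alkyne may be too slow, so that hydration of the alkyne or loss of MOM groups through adventitious acid from the silver salt takes over. The fallback sets out from 17 and comes back at 18 by a metal-free pericyclic route: heating 17 in N,N-diethylaniline at about 160 °C. The aromatic propargyl Claisen rearrangement ([3,3] shift to C2', the only open ortho carbon), enolisation, 1,5-hydrogen shift and oxa-6π electrocyclisation should give the same 2,2-dimethyl-2H-chromene. This fallback makes no compound outside the list (F0).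

**Further compounds**
F1 | step 3 | methyl 5-hydroxy-4-(methoxymethoxy)-2-(2-methyl-1-oxopropan-2-yl)benzoate | COC(=O)c1cc(O)c(OCOC)cc1C(C)(C)C=O
F2 | step 10 | racemic 5,7-bis(methoxymethoxy)-2-[4-(methoxymethoxy)-2-(2-methylbut-3-en-2-yl)-5-[(2-methylbut-3-yn-2-yl)oxy]phenyl]-8-(3-methylbut-2-en-1-yl)chroman-4-one | C=CC(C)(C)c1cc(OCOC)c(OC(C)(C)C#C)cc1C1CC(=O)c2c(OCOC)cc(OCOC)c(CC=C(C)C)c2O1
F0 | step 12 | none | none
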